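**Retrosynthetic overview**

1. The target is 9α-benzoyloxy-3β-hydroxylabda-7,13E-dien-15-oic acid. The C13–C16 unit is cut at C12–C13 (B-alkyl Suzuki coupling of a hydroborated C9 vinyl group with an (E)-enol triflate of an acetoacetate), and the vinyl group comes from a C11 aldehyde.
2. The C9 benzoate and the C7=C8 alkene are installed together from an 8-en-11-al by α-benzoyloxylation of its dienolate on the α-face.
3. Enabling feature: ring B (C5–C6–C7–C8–C9–C10) is a six-membered carbocycle fused to ring A through C5–C10, and C9 carries the one-carbon branch C11. With C11 as CHO and the alkene at C6=C7, ring B is the retron of a [4+2] cycloaddition of a C5=C6–C7=C8 diene with a C9=C10 enal, and C1–C4 of ring A is the four-atom tether.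
4. One acyclic trienal with the single stereocentre C3 therefore gives rings A and B together in step 9 by an intramolecular Diels–Alder reaction; no ring exists before that step.
5. The trienal is assembled from ethyl 2,2-dimethylacetoacetate (C2–C5, C18, C19), a crotylphosphonate (C6–C8, C17), propargyl bromide (C1, C10, C9), Me3Al (C20) and formaldehyde (C11); C3 is set by CBS reduction.

Key step: step 9

Remark: positions are named by labdane numbering (ring A = C1–C5 and C10; ring B = C5–C10; side chain C11–C16; C17 on C8; C18 and C19 on C4; C20 on C10).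

**Route**

Step 1
Reactants: 1 ethyl 2,2-dimethyl-3-oxobutanoate
Product: 2 2,2-dimethylbutane-1,3-diol (racemic)
Conditions: LiAlH4, THF, 0 °C to rt; aqueous NaOH work-up
Reagents that add atoms: none
Why: Hydride reduction of ketone and ester (LiAlH4 reduction) should give the diol; the racemic carbinol centre is oxidised again in step 2.

Step 2
Reactants: 2 2,2-dimethylbutane-1,3-diol
Product: 3 2,2-dimethyl-3-oxobutanal
Conditions: (COCl)2, DMSO, CH2Cl2, −78 °C; Et3N, −78 to 0 °C
Reagents that add atoms: none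
Why: Double Swern oxidation should give the keto aldehyde, which cannot enolise between the carbonyl groups (quaternary α-carbon) and is used as a solution because it is volatile.

Step 3
Reactants: 3 2,2-dimethyl-3-oxobutanal; 4 diethyl [(2E)-but-2-en-1-yl]phosphonate
Product: 6 (4E,6E)-3,3-dimethylocta-4,6-dien-2-one, via lithiated phosphonate 5 (not isolated)
Conditions: 4, n-BuLi, THF, −78 °C; then 3, −78 °C to rt
Reagents that add atoms: none
Why: Horner–Wadsworth–Emmons olefination through the α-carbon of the allylic phosphonate anion is selective for the aldehyde over the hindered methyl ketone and should form the new C5=C6 bond E with the crotyl E geometry retained.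

Step 4
Reactants: 6 (4E,6E)-3,3-dimethylocta-4,6-dien-2-one; 7 3-bromoprop-1-yne (propargyl bromide)
Product: 9 (7E,9E)-6,6-dimethylundeca-7,9-dien-1-yn-5-one, via lithium enolate 8 (not isolated)
Conditions: LiN(iPr)2, THF, −78 °C; then 7, −78 to 0 °C
Reagents that add atoms: none
Why: The methyl group is the only enolisable position of 6, so kinetic enolate formation and SN2 alkylation with the propargylic bromide should form the C1–C2 bond without regiochemical ambiguity.

Step 5
Reactants: 9 (7E,9E)-6,6-dimethylundeca-7,9-dien-1-yn-5-one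
Product: 10 (5S,7E,9E)-6,6-dimethylundeca-7,9-dien-1-yn-5-ol
Conditions: (R)-2-methyl-CBS-oxazaborolidine (0.2 equiv), catecholborane, toluene, −78 to −40 °C
Reagents that add atoms: none
Why: Corey–Bakshi–Shibata reduction in which the tertiary alkyl group is the large substituent (as in pinacolone), so the (R)-catalyst should give the (S)-carbinol (C3); catecholborane leaves the alkyne and the diene untouched.

Step 6
Reactants: 10 (5S,7E,9E)-6,6-dimethylundeca-7,9-dien-1-yn-5-ol
Product: 11 tert-butyl{[(5S,7E,9E)-6,6-dimethylundeca-7,9-dien-1-yn-5-yl]oxy}dimethylsilane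
Conditions: TBSOTf, 2,6-lutidine, CH2Cl2, 0 °C
Reagents that add atoms: tert-butyldimethylsilyl trifluoromethanesulfonate, CC(C)(C)[Si](C)(C)OS(=O)(=O)C(F)(F)F
Why: Silylation of the hindered secondary alcohol next to the quaternary carbon with the silyl triflate; the ether protects C3–OH from the organometallic and oxidising steps that follow.

Step 7
Reactants: 11 tert-butyl{[(5S,7E,9E)-6,6-dimethylundeca-7,9-dien-1-yn-5-yl]oxy}dimethylsilane
Product: 13 (2E,6S,8E,10E)-6-[(tert-butyldimethylsilyl)oxy]-3,7,7-trimethyldodeca-2,8,10-trien-1-ol, via alkenyldimethylalane 12 (not isolated)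
Conditions: Me3Al, Cp2ZrCl2 (0.25 equiv), CH2Cl2, 0 °C to rt; then n-BuLi, THF, −78 °C; (CH2O)n, to rt
Reagents that add atoms: trimethylaluminium, C[Al](C)C; paraformaldehyde (as formaldehyde), C=O
Why: Negishi zirconium-catalysed carboalumination adds methyl and aluminium syn across the terminal alkyne with methyl on the internal carbon, and hydroxymethylation of the alkenyl aluminate proceeds with retention, which fixes the (E)-trisubstituted C9=C10 alkene.

Step 8
Reactants: 13 (2E,6S,8E,10E)-6-[(tert-butyldimethylsilyl)oxy]-3,7,7-trimethyldodeca-2,8,10-trien-1-ol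
Product: 14 (2E,6S,8E,10E)-6-[(tert-butyldimethylsilyl)oxy]-3,7,7-trimethyldodeca-2,8,10-trienal
Conditions: MnO2, CH2Cl2, rt
Reagents that add atoms: none
Why: MnO2 oxidation is selective for the allylic alcohol and should not isomerise the (E)-enal or touch the diene.

Step 9
Reactants: 14 (2E,6S,8E,10E)-6-[(tert-butyldimethylsilyl)oxy]-3,7,7-trimethyldodeca-2,8,10-trienal
Product: 15 (1S,2S,4aR,6S,8aS)-6-[(tert-butyldimethylsilyl)oxy]-2,5,5,8a-tetramethyl-1,2,4a,5,6,7,8,8a-octahydronaphthalene-1-carbaldehyde (trans-fused; 3β-OTBS, 5α-H, 8β-CH3, 9β-CHO, 10β-CH3, alkene at C6=C7)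
Conditions: Me2AlCl (1.1 equiv), CH2Cl2, −78 to −20 °C
Reagents that add atoms: none
Why: Complexation of the formyl group by Me2AlCl lowers the LUMO of the C9=C10 enal, which should undergo a concerted, asynchronous intramolecular [4+2] cycloaddition with the C5=C6–C7=C8 diene (type 1 intramolecular Diels–Alder reaction of a 1,7,9-decatriene under Lewis acid promotion, as in trienal and trienoate cyclisations to trans-decalins). Ring B is closed as the cyclohexene of the cycloaddition by the two new bonds C5–C10 and C8–C9, and ring A is closed at the same time by the bond C5–C10 across the four-atom tether C1–C4 in a chair-like, fused (not bridged) mode. C5 and C10 are set trans because the aluminium-bound formyl group of the (E)-dienophile takes the endo position, which puts the C10 methyl group and C5–H on opposite faces; C9 (formyl β) and C8 (methyl β) follow from suprafacial addition to the (E)-enal and the (E,E)-diene and are erased in steps 11 and 12. The absolute sense is relayed from C3, whose silyloxy group should sit equatorial on the chair-like tether and so expose only one face of the diene to the dienophile. The step needs endo over exo selectivity (secured by the E geometry of the enal and by the Lewis acid) and π-facial selectivity (secured by the C3 stereocentre next to the gem-dimethyl group), while the regiochemistry is fixed by the tether. The gem-dimethyl group at C4 should favour the folded, reactive conformer.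

Step 10
Reactants: 15 (1S,2S,4aR,6S,8aS)-6-[(tert-butyldimethylsilyl)oxy]-2,5,5,8a-tetramethyl-1,2,4a,5,6,7,8,8a-octahydronaphthalene-1-carbaldehyde
Product: 16 (1S,2S,4aR,6S,8aS)-6-[(tert-butyldimethylsilyl)oxy]-2,5,5,8a-tetramethyldecahydronaphthalene-1-carbaldehyde
Conditions: H2 (1 atm), Pd/C, EtOAc, rt
Reagents that add atoms: none
Why: Heterogeneous hydrogenation of the only C=C bond (cis-disubstituted C6=C7) removes the misplaced alkene; aldehyde and silyl ether should survive, and any epimerisation at C9 is without consequence.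

Step 11
Reactants: 16 (1S,2S,4aR,6S,8aS)-6-[(tert-butyldimethylsilyl)oxy]-2,5,5,8a-tetramethyldecahydronaphthalene-1-carbaldehyde
Product: 17 (4aR,6S,8aS)-6-[(tert-butyldimethylsilyl)oxy]-2,5,5,8a-tetramethyl-3,4,4a,5,6,7,8,8a-octahydronaphthalene-1-carbaldehyde
Conditions: IBX (1.5 equiv), DMSO/fluorobenzene, 70 °C
Reagents that add atoms: none
Why: IBX dehydrogenation of the aldehyde can only form the C8=C9 bond because C10 is quaternary; it erases the C8 and C9 stereocentres and gives a tetrasubstituted enal of the β-cyclocitral type.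

Step 12
Reactants: 17 (4aR,6S,8aS)-6-[(tert-butyldimethylsilyl)oxy]-2,5,5,8a-tetramethyl-3,4,4a,5,6,7,8,8a-octahydronaphthalene-1-carbaldehyde
Product: 19 (1R,4aS,6S,8aS)-6-[(tert-butyldimethylsilyl)oxy]-1-formyl-2,5,5,8a-tetramethyl-1,4,4a,5,6,7,8,8a-octahydronaphthalen-1-yl benzoate, via potassium dienolate 18 (not isolated)
Conditions: KOtBu (1.05 equiv), THF, 0 °C; then (PhCO2)2, −78 to −40 °C
Reagents that add atoms: dibenzoyl peroxide, O=C(OOC(=O)c1ccccc1)c1ccccc1
Why: γ-Deprotonation at C7 under equilibrating conditions should give the endocyclic dienolate (as with β-cyclocitral), which attacks the peroxide oxygen through its α-carbon C9 from the α-face, anti to the axial C10 methyl group (as in the 9α-hydroxylation of drimane dienolates); this electrophilic α-benzoyloxylation of an enolate sets C9 and moves the alkene to C7=C8 in one step.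

Step 13
Reactants: 19 (1R,4aS,6S,8aS)-6-[(tert-butyldimethylsilyl)oxy]-1-formyl-2,5,5,8a-tetramethyl-1,4,4a,5,6,7,8,8a-octahydronaphthalen-1-yl benzoate
Product: 20 (1R,4aS,6S,8aS)-6-[(tert-butyldimethylsilyl)oxy]-1-ethenyl-2,5,5,8a-tetramethyl-1,4,4a,5,6,7,8,8a-octahydronaphthalen-1-yl benzoate
Conditions: Ph3PCH3Br, KN(SiMe3)2, THF, 0 °C; then 19, −78 to 0 °C
Reagents that add atoms: methyltriphenylphosphonium bromide, C[P+](c1ccccc1)(c1ccccc1)c1ccccc1.[Br-]
Why: Wittig methylenation of the non-enolisable aldehyde; the benzoate carbonyl is far less electrophilic toward the ylide at low temperature.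

Step 14
Reactants: 21 2-(trimethylsilyl)ethanol; 22 2,2,6-trimethyl-4H-1,3-dioxin-4-one
Product: 24 2-(trimethylsilyl)ethyl 3-oxobutanoate, via acetylketene 23 (not isolated)
Conditions: toluene, 110 °C, acetone distilled off
Reagents that add atoms: none
Why: Thermal retro-[4+2] fragmentation of the dioxinone gives acetylketene, which the alcohol traps (acetoacetylation).

Step 15
Reactants: 24 2-(trimethylsilyl)ethyl 3-oxobutanoate
Product: 25 2-(trimethylsilyl)ethyl (2E)-3-{[(trifluoromethyl)sulfonyl]oxy}but-2-enoate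
Conditions: Tf2O, aq. Me4NOH, hexanes, 5 °C
Reagents that add atoms: trifluoromethanesulfonic anhydride, O=S(=O)(OS(=O)(=O)C(F)(F)F)C(F)(F)F
Why: O-Triflation of the non-chelated tetramethylammonium enolate in a two-phase medium should give the (E)-enol triflate (triflate trans to the ester), the geometry needed for the 13E alkene.

Step 16
Reactants: 20 (1R,4aS,6S,8aS)-6-[(tert-butyldimethylsilyl)oxy]-1-ethenyl-2,5,5,8a-tetramethyl-1,4,4a,5,6,7,8,8a-octahydronaphthalen-1-yl benzoate; 25 2-(trimethylsilyl)ethyl (2E)-3-{[(trifluoromethyl)sulfonyl]oxy}but-2-enoate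
Product: 27 2-(trimethylsilyl)ethyl (2E)-5-[(1R,4aS,6S,8aS)-1-(benzoyloxy)-6-[(tert-butyldimethylsilyl)oxy]-2,5,5,8a-tetramethyl-1,4,4a,5,6,7,8,8a-octahydronaphthalen-1-yl]-3-methylpent-2-enoate, via B-alkyl-9-BBN borane 26 (not isolated)
Conditions: 9-BBN, THF, 0 °C to rt; then 25, PdCl2(dppf) (5 mol%), Ph3As, Cs2CO3, DMF/H2O, rt
Reagents that add atoms: none
Why: 9-BBN places boron only on the terminal carbon of the monosubstituted alkene (the trisubstituted C7=C8 alkene is inert), and the B-alkyl Suzuki–Miyaura coupling proceeds with retention of the triflate geometry, so the C12–C13 bond and the (13E)-enoate should form in one operation.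

Step 17
Reactants: 27 2-(trimethylsilyl)ethyl (2E)-5-[(1R,4aS,6S,8aS)-1-(benzoyloxy)-6-[(tert-butyldimethylsilyl)oxy]-2,5,5,8a-tetramethyl-1,4,4a,5,6,7,8,8a-octahydronaphthalen-1-yl]-3-methylpent-2-enoate
Product: 28 (2E)-5-[(1R,4aS,6S,8aS)-1-(benzoyloxy)-6-hydroxy-2,5,5,8a-tetramethyl-1,4,4a,5,6,7,8,8a-octahydronaphthalen-1-yl]-3-methylpent-2-enoic acid (CNP0288577.1)
Conditions: Bu4NF, THF, 0 to 40 °C; aq. NH4Cl work-up
Reagents that add atoms: none
Why: Fluoride should cleave the silyl ether and the 2-(trimethylsilyl)ethyl ester (β-elimination with loss of ethene) in one operation, leaving the hindered tertiary benzoate and both alkenes untouched.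

**Compound list**

1 | ethyl 2,2-dimethyl-3-oxobutanoate | CCOC(=O)C(C)(C)C(C)=O | starting material
2 | 2,2-dimethylbutane-1,3-diol (racemic) | CC(O)C(C)(C)CO | intermediate
3 | 2,2-dimethyl-3-oxobutanal | CC(=O)C(C)(C)C=O | intermediate
4 | diethyl [(2E)-but-2-en-1-yl]phosphonate | C/C=C/CP(=O)(OCC)OCC | starting material
5 | lithiated diethyl [(2E)-but-2-en-1-yl]phosphonate (not isolated) | C/C=C/[CH-]P(=O)(OCC)OCC.[Li+] | intermediate
6 | (4E,6E)-3,3-dimethylocta-4,6-dien-2-one | C/C=C/C=C/C(C)(C)C(C)=O | intermediate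
7 | 3-bromoprop-1-yne | C#CCBr | starting material
8 | lithium enolate of 6 (not isolated) | C/C=C/C=C/C(C)(C)C(=C)[O-].[Li+] | intermediate
9 | (7E,9E)-6,6-dimethylundeca-7,9-dien-1-yn-5-one | C/C=C/C=C/C(C)(C)C(=O)CCC#C | intermediate
10 | (5S,7E,9E)-6,6-dimethylundeca-7,9-dien-1-yn-5-ol | C#CCC[C@H](O)C(C)(C)/C=C/C=C/C | intermediate
11 | tert-butyl{[(5S,7E,9E)-6,6-dimethylundeca-7,9-dien-1-yn-5-yl]oxy}dimethylsilane | C#CCC[C@H](O[Si](C)(C)C(C)(C)C)C(C)(C)/C=C/C=C/C | intermediate
12 | dimethyl[(1E,5S,7E,9E)-5-[(tert-butyldimethylsilyl)oxy]-2,6,6-trimethylundeca-1,7,9-trien-1-yl]alumane (not isolated) | C[Al](C)/C=C(\C)CC[C@H](O[Si](C)(C)C(C)(C)C)C(C)(C)/C=C/C=C/C | intermediate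
13 | (2E,6S,8E,10E)-6-[(tert-butyldimethylsilyl)oxy]-3,7,7-trimethyldodeca-2,8,10-trien-1-ol | OC/C=C(\C)CC[C@H](O[Si](C)(C)C(C)(C)C)C(C)(C)/C=C/C=C/C | intermediate
14 | (2E,6S,8E,10E)-6-[(tert-butyldimethylsilyl)oxy]-3,7,7-trimethyldodeca-2,8,10-trienal | O=C/C=C(\C)CC[C@H](O[Si](C)(C)C(C)(C)C)C(C)(C)/C=C/C=C/C | intermediate
15 | (1S,2S,4aR,6S,8aS)-6-[(tert-butyldimethylsilyl)oxy]-2,5,5,8a-tetramethyl-1,2,4a,5,6,7,8,8a-octahydronaphthalene-1-carbaldehyde | C[C@H]1C=C[C@H]2C(C)(C)[C@@H](O[Si](C)(C)C(C)(C)C)CC[C@]2(C)[C@H]1C=O | intermediate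
16 | (1S,2S,4aR,6S,8aS)-6-[(tert-butyldimethylsilyl)oxy]-2,5,5,8a-tetramethyldecahydronaphthalene-1-carbaldehyde | C[C@H]1CC[C@H]2C(C)(C)[C@@H](O[Si](C)(C)C(C)(C)C)CC[C@]2(C)[C@H]1C=O | intermediate
17 | (4aR,6S,8aS)-6-[(tert-butyldimethylsilyl)oxy]-2,5,5,8a-tetramethyl-3,4,4a,5,6,7,8,8a-octahydronaphthalene-1-carbaldehyde | CC=1CC[C@H]2C(C)(C)[C@@H](O[Si](C)(C)C(C)(C)C)CC[C@]2(C)C=1C=O | intermediate
18 | potassium dienolate of 17 (C7=C8 and C9=C11–O; not isolated) | CC1=CC[C@H]2C(C)(C)[C@@H](O[Si](C)(C)C(C)(C)C)CC[C@]2(C)C1=C[O-].[K+] | intermediate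
19 | (1R,4aS,6S,8aS)-6-[(tert-butyldimethylsilyl)oxy]-1-formyl-2,5,5,8a-tetramethyl-1,4,4a,5,6,7,8,8a-octahydronaphthalen-1-yl benzoate | CC1=CC[C@H]2C(C)(C)[C@@H](O[Si](C)(C)C(C)(C)C)CC[C@]2(C)[C@]1(C=O)OC(=O)c1ccccc1 | intermediate
20 | (1R,4aS,6S,8aS)-6-[(tert-butyldimethylsilyl)oxy]-1-ethenyl-2,5,5,8a-tetramethyl-1,4,4a,5,6,7,8,8a-octahydronaphthalen-1-yl benzoate | CC1=CC[C@H]2C(C)(C)[C@@H](O[Si](C)(C)C(C)(C)C)CC[C@]2(C)[C@]1(C=C)OC(=O)c1ccccc1 | intermediate
21 | 2-(trimethylsilyl)ethanol | C[Si](C)(C)CCO | starting material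
22 | 2,2,6-trimethyl-4H-1,3-dioxin-4-one | CC1=CC(=O)OC(C)(C)O1 | starting material
23 | acetylketene (not isolated) | CC(=O)C=C=O | intermediate
24 | 2-(trimethylsilyl)ethyl 3-oxobutanoate | CC(=O)CC(=O)OCC[Si](C)(C)C | intermediate
25 | 2-(trimethylsilyl)ethyl (2E)-3-{[(trifluoromethyl)sulfonyl]oxy}but-2-enoate | C/C(OS(=O)(=O)C(F)(F)F)=C\C(=O)OCC[Si](C)(C)C | intermediate
26 | B-alkyl-9-BBN adduct of 20 (boron on C12; not isolated) | CC1=CC[C@H]2C(C)(C)[C@@H](O[Si](C)(C)C(C)(C)C)CC[C@]2(C)[C@]1(CCB1C3CCCC1CCC3)OC(=O)c1ccccc1 | intermediate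
27 | 2-(trimethylsilyl)ethyl (2E)-5-[(1R,4aS,6S,8aS)-1-(benzoyloxy)-6-[(tert-butyldimethylsilyl)oxy]-2,5,5,8a-tetramethyl-1,4,4a,5,6,7,8,8a-octahydronaphthalen-1-yl]-3-methylpent-2-enoate | CC1=CC[C@H]2C(C)(C)[C@@H](O[Si](C)(C)C(C)(C)C)CC[C@]2(C)[C@]1(CC/C(C)=C/C(=O)OCC[Si](C)(C)C)OC(=O)c1ccccc1 | intermediate
28 | (2E)-5-[(1R,4aS,6S,8aS)-1-(benzoyloxy)-6-hydroxy-2,5,5,8a-tetramethyl-1,4,4a,5,6,7,8,8a-octahydronaphthalen-1-yl]-3-methylpent-2-enoic acid | CC1=CC[C@H]2C(C)(C)[C@@H](O)CC[C@]2(C)[C@]1(CC/C(C)=C/C(=O)O)OC(=O)c1ccccc1 | target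

**Summary**

Total step count: 17. Longest linear sequence: 15 steps (steps 1–13, 16 and 17); steps 14 and 15 prepare the coupling partner 25.

Steps most likely to fail:

Step 9. The β,β-disubstituted enal may be too weakly activated by Me2AlCl, so that cyclisation is slow and Lewis-acid-induced decomposition of the diene or erosion of the endo (trans-fusion) preference takes over. The dienophile would then be activated as a cation instead. Trienal 14 would be converted with 1,2-bis(trimethylsilyloxy)ethane and catalytic TMSOTf (CH2Cl2, −78 °C) into the dioxolane acetal of the trienal F1. With further TMSOTf this acetal should ionise to an alkoxyallyl cation and undergo the ionic intramolecular Diels–Alder reaction at −78 °C to give the dioxolane acetal of the adduct F2. Mild aqueous acid (PPTS, acetone/H2O) would then return aldehyde 15.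

Step 12. The dienolate may be acylated on oxygen by the peroxide, or carbon–oxygen bond formation at the fully substituted C9 may be too slow to compete with attack through C7. Oxygen transfer and acylation would then be separated. Dienolate 18, generated from 17 as in step 12, would be hydroxylated with 2-(phenylsulfonyl)-3-phenyloxaziridine (THF, −78 °C), an oxidant that can transfer only oxygen and reacts at the α-carbon from the α-face, to give the 9α-hydroxy aldehyde F3. Deprotonation with LiN(SiMe3)2 and acylation with benzoyl chloride (THF, −78 to 0 °C) would give benzoate 19.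

Step 16. Oxidative addition of zerovalent palladium into the tertiary allylic benzoate (C7=C8–C9–O) may compete with the cross-coupling, or hydroboration of the hindered vinyl group may stall. The side chain would then be built without palladium from aldehyde 19. Horner–Wadsworth–Emmons reaction with dimethyl (2-oxopropyl)phosphonate (LiCl, iPr2NEt, MeCN) should give the (E)-enone F4. Conjugate reduction with [(Ph3P)CuH]6 (toluene, rt) should give the methyl ketone F5. A second Horner–Wadsworth–Emmons olefination with 2-(trimethylsilyl)ethyl (diethoxyphosphoryl)acetate (NaH, THF) should give ester 27 after removal of the minor Z isomer.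

**Further compounds**

F1 | step 9 | 2-[(1E,5S,7E,9E)-5-[(tert-butyldimethylsilyl)oxy]-2,6,6-trimethylundeca-1,7,9-trien-1-yl]-1,3-dioxolane | O1CCOC1/C=C(\C)CC[C@H](O[Si](C)(C)C(C)(C)C)C(C)(C)/C=C/C=C/C
F2 | step 9 | 2-[(1S,2S,4aR,6S,8aS)-6-[(tert-butyldimethylsilyl)oxy]-2,5,5,8a-tetramethyl-1,2,4a,5,6,7,8,8a-octahydronaphthalen-1-yl]-1,3-dioxolane | C[C@H]1C=C[C@H]2C(C)(C)[C@@H](O[Si](C)(C)C(C)(C)C)CC[C@]2(C)[C@H]1C1OCCO1
F3 | step 12 | (1R,4aS,6S,8aS)-6-[(tert-butyldimethylsilyl)oxy]-1-hydroxy-2,5,5,8a-tetramethyl-1,4,4a,5,6,7,8,8a-octahydronaphthalene-1-carbaldehyde | CC1=CC[C@H]2C(C)(C)[C@@H](O[Si](C)(C)C(C)(C)C)CC[C@]2(C)[C@]1(C=O)O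
F4 | step 16 | (1R,4aS,6S,8aS)-6-[(tert-butyldimethylsilyl)oxy]-2,5,5,8a-tetramethyl-1-[(1E)-3-oxobut-1-en-1-yl]-1,4,4a,5,6,7,8,8a-octahydronaphthalen-1-yl benzoate | CC1=CC[C@H]2C(C)(C)[C@@H](O[Si](C)(C)C(C)(C)C)CC[C@]2(C)[C@]1(/C=C/C(C)=O)OC(=O)c1ccccc1
F5 | step 16 | (1R,4aS,6S,8aS)-6-[(tert-butyldimethylsilyl)oxy]-2,5,5,8a-tetramethyl-1-(3-oxobutyl)-1,4,4a,5,6,7,8,8a-octahydronaphthalen-1-yl benzoate | CC1=CC[C@H]2C(C)(C)[C@@H](O[Si](C)(C)C(C)(C)C)CC[C@]2(C)[C@]1(CCC(C)=O)OC(=O)c1ccccc1
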